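The autumn flask, with less starting material than the spring flask, made target faster: on average 0.00300 M h⁻¹ up to 3.2 h against 5.92 × 10⁻⁴ M h⁻¹ up to 9.8 h, with 0.0096 M and 0.0058 M of target made. From these readings I took an order in starting material of −1.01, which is substrate inhibition. The summer flask's reading of 0.0118 M at 9.8 h gives an average turnover rate per free catalyst charged of 0.0803 h⁻¹. The autumn flask's target fell from 0.0502 M at 30 h to 0.0361 M at 73 h, which I read as a first-order loss of 0.00767 h⁻¹.

| flask | starting material | free catalyst | target | time |
|---|---|---|---|---|
| summer | 0.150 M | 0.0150 M |  |  |
| autumn | 0.0600 M | 0.0150 M |  |  |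
| noon | 0.150 M | 0.0150 M | 0.0750 M |  |
| spring | 0.300 M | 0.0150 M |  |  |
| midnight | 0.150 M | 0.00500 M |  | 73 h |

- summer run (time / h: [target] / M): 3.2: 0.0042; 9.8: 0.0118; 19: 0.0217; 30: 0.0350; 43: 0.0507; 57: 0.0695; 73: 0.1048
- autumn run (time / h: [target] / M): 3.2: 0.0096; 9.8: 0.0371; 19: 0.0551; 30: 0.0502; 43: 0.0459; 57: 0.0413; 73: 0.0361
- noon run (time / h: [target] / M): 3.2: 0.0771; 9.8: 0.0814; 19: 0.0870; 30: 0.0949; 43: 0.1052; 57: 0.1182; 73: 0.1475
- spring run (time / h: [target] / M): 3.2: 0.0022; 9.8: 0.0058; 19: 0.0107; 30: 0.0165; 43: 0.0211; 57: 0.0265; 73: 0.0309

(standard deviation of a reading: 4 × 10⁻⁴ M)

- Overall: starting material -> target, with free catalyst as catalyst.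
- Constant volume, constant temperature.
- What is held in complexes is read along with the free species.
- An order is taken over about fifteen percent of the charge, up and down.

1. order of the initial rate in [starting material], near the charge of the summer run, the rate being that where two percent of its starting material are target (one fixed amount of target, the same in the runs compared)
2. target in the midnight run at 73 h, as a share of the starting material charged

The midnight flask holds a third of the summer flask's catalyst, and no run varied catalyst. That order in starting material fits a step by one unbound catalyst, first order in catalyst, or a step joining held and unbound catalyst, second order. My bound from above took first order without loss: 19.5% of the charge. My bound from below took second order, with target made at the start and standing the full 73 h: 3.72%.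

Steady making tightens the top, since 73 h then count as 55.9 h: first order gives 15.0%. The bottom stayed where it was. Second order with steady making gives 1.50 kept turnovers, the target standing per catalyst charged, or 4.99%, which is an estimate inside the bracket and no bound. I committed to this estimate, as a guess at the step.

The forecast gave −1 and 18.7%, on this ground: “No run varied catalyst, so I assume first order”. Its figure is the summer curve with its clock scaled as if first order in everything but starting material, above my tightened top.

The midnight flask gave 4.13%, with order −1.0. That is 1.24 kept turnovers, fewer than my 1.50.

    free catalyst + starting material ⇌ catalyst-substrate complex, settled at all times (131.0 L mol⁻¹)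
    catalyst-substrate complex + free catalyst → target + 2 free catalyst (107.6 L mol⁻¹ h⁻¹)
    free catalyst + starting material → spent catalyst + starting material (0.2977 L mol⁻¹ h⁻¹)
    target → decomposed product (0.007632 h⁻¹)

The step that makes target joins a catalyst-substrate complex to a free catalyst. For the spring flask I scaled the hourly turnovers by the summer charge over the spring charge, which gives 2.24 kept turnovers at 73 h, and its last reading stands at 2.06.

The numbers in the tables were generated by integration for substances that don't exist, and the scatter is random.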